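(Readings and results are simulated on assumed constants; scatter was added.)

How high does target stand in the flask, when, and what could the two settings we can turn, time and charge, do to that height?

| flask | starting material | remark | time |
|---|---|---|---|
| eta | 0.063 M | the very flask that is asked about, followed so far |  |
| delta | 0.032 M | run made earlier |  |
| flask | 0.063 M |  | 40 h |

| run | time / h | target / % | starting material / % |
|---|---|---|---|
| eta | 0.167 | 26.1 | 65.6 |
| eta | 0.417 | 37.3 | 48.2 |
| eta | 1.33 | 35.6 | 37.8 |
| eta | 3.00 | 24.2 | 32.9 |
| eta | 8.00 | 7.0 | 20.2 |
| delta | 0.417 | 26.0 | 64.7 |
| delta | 1.33 | 27.3 | 52.3 |
| delta | 4.00 | 16.4 | 41.0 |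
| delta | 12.0 | 3.3 | 20.5 |
| delta | 40.0 | 0 | 6.6 |

(scatter of a reading: 0.5 percentage points)

- in percentages every species weighs as the starting material in it: one target counts as two
- a reading or a percentage of target counts all its forms, free or not
- a reading of starting material is of its free form alone

* time up to 40 h at which target stands highest
* the amount of target, in percent of the starting material charged, at that time
* earliest time at which at least nineteen twentieths of that best amount are there
* latest time at which they still are

Time first. In the eta run, which is this flask followed so far, target reads 37.3 % at 0.417 h, its highest reading, and 35.6 % at 1.33 h. The top therefore lies between 0.167 h and 1.33 h, and our own reckoning for the flask is that reading plus a small upward correction.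

Charge next. The delta run has about half the charge, and its highest reading is 27.3 %. By hand, we take each highest reading to sit a like small step below its own top. The charge exponent, the logarithm of the ratio of the two heights over the logarithm of the ratio of the two charges, then reads 0.461, with the scatter of its readings. So between the delta charge and the eta charge, with all else held, height goes close to the square root of the charge; we read nothing from this about charges above the eta charge.

The forecast gives a best of 39 % (38 % to 40.5 %) at 0.7 h (0.55 h to 0.9 h), open at 0.4 h (0.33 h to 0.47 h) and shut at 1.15 h (0.95 h to 1.3 h), on the ground of “reversible dimerisation, with target returning to starting material”.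

The flask gives 39.8 % at 0.689 h, open at 0.427 h and shut at 1.12 h, each within the forecast's range.

    2 starting material ⇌ target (K = 12.0 M⁻¹, k = 0.350 M⁻¹ min⁻¹)
    starting material + target ⇌ idle adduct, settled at all times (K = 41.0 M⁻¹)
    target → over-reaction product (k = 0.0130 min⁻¹)

The flask's 39.8 % counts target held in idle adduct, which stands at 31.3 % at 0.689 h. A run at a lower charge can take the best out of the forecast's range, and one neighbouring flask shows it. For the neighbouring flask at 0.025 M, with time and all else held, we carry the flask's top down by the charge exponent of 0.461, which gives 26.0 %. That neighbour's best comes out at 25.6 %, under the forecast's low end of 38 %.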